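Retrosynthesis: the C3–O acyl bond is cut first. The three oxygen functions of the core (C3–OH, C9–OH, C8=O) are then removed to leave a hydrocarbon. Finally C5–C10, C6–C7 and the C5–C14 methyl bond are opened to an acyclic farnesyl chain, and the acid is cut at C4'=C5'.
Enabling feature: ring A (C1–C5, C10) and ring B (C5–C10), the cis-vicinal methyl groups on C4 and C5, and the three-carbon unit on C7 together make up the carbon skeleton of (+)-aristolochene. The absolute configuration at C4 and C5 is also the same.
Forward, rings: farnesol is converted to its diphosphate. One cyclase reaction then closes the ten-membered ring first and both six-membered rings in a single transannular event.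
Forward, editing of the bicycle: C8 by allylic oxidation; C10–H and C9–O by dissolving-metal reduction and Rubottom oxidation; the 7(11)-alkene by conjugation; C3–OH by P450 hydroxylation; then ester formation and desilylation.
Stereochemistry: C4 and C5 come from the cyclase, C10 from axial protonation, C9 from α-face attack anti to C14, and C3 from retentive hydroxylation of the equatorial C–H. The 6'E alkene comes from the starting enone and 2'E,4'E from the olefination.
Key step: step 3

Remark: eremophilane numbering is used (C14 on C5, C15 on C4, C11–C13 on C7; primed numbers for the acid), and β is the face of C14 and C15. It is assumed that the recombinant proteins (aristolochene synthase, P450BM3 variants, phosphite dehydrogenase) are made by routine expression in E. coli and count as catalysts. Compounds 1, 13 and 14 are commercial.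

Step 1
Reactants: 1 (2E,6E)-farnesol
Product: 2 (2E,6E)-farnesyl bromide
Conditions: PBr3 (0.4 equiv), Et2O, −10 °C
Reagents that add atoms: phosphorus tribromide, BrP(Br)Br
Why: Low-temperature SN2 substitution of the activated primary allylic alcohol by bromide is the standard entry to farnesyl halides and should leave both E-trisubstituted alkenes in place without allylic transposition.

Step 2
Reactants: 2 (2E,6E)-farnesyl bromide
Product: 3 (2E,6E)-farnesyl diphosphate (handled as its ammonium salt, drawn as the free acid)
Conditions: (Bu4N)3HP2O7 (2 equiv), MeCN, rt; cation-exchange resin (NH4+ form), aq NH4HCO3; cellulose chromatography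
Reagents that add atoms: tris(tetrabutylammonium) hydrogen diphosphate, CCCC[N+](CCCC)(CCCC)CCCC.CCCC[N+](CCCC)(CCCC)CCCC.CCCC[N+](CCCC)(CCCC)CCCC.OP(=O)([O-])OP(=O)([O-])[O-]
Why: SN2 displacement of a primary allylic halide by the organic-soluble diphosphate anion, followed by cation exchange, is the established preparation of allylic diphosphates and does not touch the alkene geometry.

Step 3
Reactants: 3 (2E,6E)-farnesyl diphosphate
Product: 5 (+)-aristolochene, via germacrene A 4 (not isolated)
Conditions: recombinant aristolochene synthase (Aspergillus terreus), MgCl2, HEPES buffer pH 7.5, glycerol, dithiothreitol, pentane overlay, 30 °C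
Reagents that add atoms: none
Why: Magnesium-assisted ionisation of the diphosphate of 3 gives an allylic cation at C6 that is captured by the distal C7=C11 alkene (C6–C7 bond), and loss of a C12 proton leaves enzyme-bound 4; reprotonation of 4 at C1 lets the C4=C5 alkene attack C10 (C5–C10 bond), after which a 1,2-hydride shift from C5 to C4, a 1,2-shift of the C14 methyl group from C10 to C5 (C5–C14 bond) and loss of a C9 proton give 5. The closest known reaction type is this very reaction, the ionisation-initiated (class one) sesquiterpene cyclase conversion of the native substrate by aristolochene synthase. The ten-membered ring closes by a macrocyclisation that is exo at the C7=C11 alkene (the charge moves to the tertiary C11 outside the ring), and rings A and B then close together in one transannular cation–alkene addition, endo with respect to ring A (both alkene carbons C4 and C5 end up in it) and exo with respect to ring B. Since 3 is achiral, all three new stereocentres are controlled by the chiral contour of the active site: C7 by the alkene face offered to C6, C5 by the migration of C14 anti to the departing hydride, and C4 by the face that receives that hydride, which makes C14 and C15 cis. The step needs bonding of C6 to C7 rather than to C1 or C11, protonation of 4 at C1 only and final deprotonation at C9 rather than C1; the substrate secures the first through its 2E,6E geometry and the Markovnikov bias of its trisubstituted alkenes (tertiary cations at C11, C10 and C4), the enzyme template secures the others, and the Aspergillus terreus enzyme is preferred because it is known for high product fidelity.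

Step 4
Reactants: 5 (+)-aristolochene
Product: 6 eremophila-9,11-dien-8-one (4β,5β-dimethyl, 7α-isopropenyl; (3S,4aR,5S)-4a,5-dimethyl-3-(prop-1-en-2-yl)-4,4a,5,6,7,8-hexahydronaphthalen-2(3H)-one)
Conditions: CrO3, 3,5-dimethylpyrazole, CH2Cl2, −20 °C
Reagents that add atoms: chromium trioxide, O=[Cr](=O)=O
Why: Allylic oxidation by the hexavalent chromium–pyrazole reagent takes the ring methylene next to the CH terminus of the trisubstituted alkene (C8), the regiochemistry known from valencene to nootkatone and from 5-ene steroids to 7-ketones, while the less electron-rich isopropenyl group and C1 should react more slowly and the non-basic medium preserves C7 and the deconjugated alkene.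

Step 5
Reactants: 6 eremophila-9,11-dien-8-one
Product: 8 8-(tert-butyldimethylsilyloxy)-10αH-eremophila-8,11-diene, via lithium enolate 7 (not isolated)
Conditions: Li, NH3(l)/THF, t-BuOH (1 equiv), −78 °C; NH3 removed cold; TBSCl, DMPU, THF, −78 °C to 0 °C
Reagents that add atoms: tert-butyldimethylsilyl chloride, CC(C)(C)[Si](C)(C)Cl
Why: Dissolving-metal (Birch-type) enone reduction places an axial hydrogen on C10 because overlap with the enolate favours the trans-decalin (10αH), the isolated isopropenyl group is not reduced, and the enolate, generated only between C8 and C9, is fixed on oxygen by silylation.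

Step 6
Reactants: 8 8-(tert-butyldimethylsilyloxy)-10αH-eremophila-8,11-diene
Product: 10 9α-(tert-butyldimethylsilyloxy)-10αH-eremophil-11-en-8-one, via silyloxy epoxide 9 (not isolated)
Conditions: mCPBA (1.05 equiv), hexane/CH2Cl2, −15 °C to rt
Reagents that add atoms: 3-chloroperbenzoic acid, O=C(OO)c1cccc(Cl)c1
Why: In this Rubottom oxidation the electron-rich silyl enol ether is epoxidised far faster than the 1,1-disubstituted alkene and from the α face, because the axial C14 methyl group covers the β face (as in 2-ene steroids), and opening of 9 with 1,4-silyl shift leaves the equatorial 9α-silyloxy ketone, so the C9 protecting group arrives with the oxidation.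

Step 7
Reactants: 10 9α-(tert-butyldimethylsilyloxy)-10αH-eremophil-11-en-8-one
Product: 11 9α-(tert-butyldimethylsilyloxy)-10αH-eremophil-7(11)-en-8-one
Conditions: DBU (cat.), toluene, 60 °C
Reagents that add atoms: none
Why: Base-catalysed isomerisation of a β,γ- to an α,β-unsaturated ketone by deprotonation at C7 and reprotonation at C13 (isopulegone-to-pulegone type) moves the alkene into the tetrasubstituted 7(11) position, erases C7 and cannot harm C9, whose equatorial silyloxy group is already the more stable epimer.

Step 8
Reactants: 11 9α-(tert-butyldimethylsilyloxy)-10αH-eremophil-7(11)-en-8-one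
Product: 12 3α-hydroxy-9α-(tert-butyldimethylsilyloxy)-10αH-eremophil-7(11)-en-8-one
Conditions: P450BM3 (CYP102A1) variant picked from an active-site library (positions 75, 78, 82, 87, 328), E. coli lysate, NADP+ (cat.), phosphite dehydrogenase, Na2HPO3, air, potassium phosphate buffer pH 8.0, 2% DMSO, 25 °C
Reagents that add atoms: dioxygen, O=O
Why: Proposed new method: the ferryl (tetravalent oxoiron) porphyrin radical cation of the enzyme abstracts hydrogen from an unactivated methylene and returns hydroxyl to the same face (rebound, retention), so attack on the exposed equatorial 3α-H gives the equatorial 3α-alcohol directly; C3 sits at the hydrocarbon end of the long molecular axis, farthest from the electron-withdrawing C8 ketone and the bulky C9 silyl ether that should stay near the mouth of the substrate channel, while discrimination against C2, C12/C13 and the 7(11)-alkene must come from the variant found by screening; the closest known reaction types are the C3 hydroxylation of ring A of sclareolide-type trans-decalins by engineered P450BM3 and the C3 hydroxylation of the eremophilane hydrocarbon 5-epi-aristolochene by the plant enzyme CYP71D20, neither yet shown on an aristolochene-derived ketone.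

Step 9
Reactants: 13 (E)-non-3-en-2-one; 14 triethyl (E)-4-phosphonocrotonate
Product: 16 ethyl (2E,4E,6E)-5-methyldodeca-2,4,6-trienoate, via lithiated phosphonate 15 (not isolated)
Conditions: 14, LiN(SiMe3)2, THF/DMPU, −78 °C; then 13, −78 °C to rt; chromatography
Reagents that add atoms: none
Why: In this vinylogous Horner–Wadsworth–Emmons olefination the phosphonate anion adds 1,2 to the methyl ketone, reversible addition favours the E-trisubstituted C4'=C5' alkene, the crotonate alkene stays E and the 6'E alkene of 13 is untouched, and the minor 4'Z isomer is removed by chromatography here and by crystallisation of 18.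

Step 10
Reactants: 16 ethyl (2E,4E,6E)-5-methyldodeca-2,4,6-trienoate
Product: 18 (2E,4E,6E)-5-methyldodeca-2,4,6-trienoic acid, via lithium trienoate 17 (not isolated)
Conditions: LiOH, THF/EtOH/H2O, rt; 1 M HCl; recrystallisation
Reagents that add atoms: lithium hydroxide, [Li+].[OH-]
Why: Saponification by acyl–oxygen cleavage followed by acidification is routine for conjugated polyenoates and does not change the alkene geometry at room temperature.

Step 11
Reactants: 12 3α-hydroxy-9α-(tert-butyldimethylsilyloxy)-10αH-eremophil-7(11)-en-8-one; 18 (2E,4E,6E)-5-methyldodeca-2,4,6-trienoic acid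
Product: 19 9α-(tert-butyldimethylsilyloxy)-8-oxo-10αH-eremophil-7(11)-en-3α-yl (2E,4E,6E)-5-methyldodeca-2,4,6-trienoate
Conditions: N,N'-diisopropylcarbodiimide, DMAP (cat.), CH2Cl2, 0 °C to rt
Reagents that add atoms: none
Why: Steglich esterification (carbodiimide activation with DMAP as acyl-transfer catalyst) meets a single free hydroxyl group, the equatorial C3–OH, keeps the C3–O bond and hence the configuration, and is mild enough to avoid deconjugation of the trienoyl unit.

Step 12
Reactants: 19 9α-(tert-butyldimethylsilyloxy)-8-oxo-10αH-eremophil-7(11)-en-3α-yl (2E,4E,6E)-5-methyldodeca-2,4,6-trienoate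
Product: 20 9α-hydroxy-8-oxo-10αH-eremophil-7(11)-en-3α-yl (2E,4E,6E)-5-methyldodeca-2,4,6-trienoate (target)
Conditions: HF·pyridine, THF, 0 °C to rt
Reagents that add atoms: none
Why: Fluoride-driven Si–O cleavage in a weakly acidic medium frees the C9 hydroxyl group without ketol shift, ester cleavage or alkene isomerisation, all of which a basic fluoride source could provoke.

Compound list
1 | (2E,6E)-farnesol | CC(C)=CCC/C(C)=C/CC/C(C)=C/CO | starting material
2 | (2E,6E)-farnesyl bromide | CC(C)=CCC/C(C)=C/CC/C(C)=C/CBr | intermediate
3 | (2E,6E)-farnesyl diphosphate | CC(C)=CCC/C(C)=C/CC/C(C)=C/COP(=O)(O)OP(=O)(O)O | intermediate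
4 | (S)-germacrene A (enzyme-bound, not isolated) | CC(=C)[C@H]1CC/C(C)=C/CC/C(C)=C/C1 | intermediate
5 | (+)-aristolochene, (4S,4aR,6S)-4,4a-dimethyl-6-(prop-1-en-2-yl)-1,2,3,4,4a,5,6,7-octahydronaphthalene | C1CCC2=CC[C@H](C(C)=C)C[C@]2(C)[C@H]1C | intermediate
6 | eremophila-9,11-dien-8-one (4β,5β-dimethyl, 7α-isopropenyl) | C1CCC2=CC(=O)[C@H](C(C)=C)C[C@]2(C)[C@H]1C | intermediate
7 | lithium 10αH-eremophila-8,11-dien-8-olate (not isolated) | C1CC[C@H]2C=C([O-])[C@H](C(C)=C)C[C@]2(C)[C@H]1C.[Li+] | intermediate
8 | 8-(tert-butyldimethylsilyloxy)-10αH-eremophila-8,11-diene | C1CC[C@H]2C=C(O[Si](C)(C)C(C)(C)C)[C@H](C(C)=C)C[C@]2(C)[C@H]1C | intermediate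
9 | 8α,9α-epoxy-8β-(tert-butyldimethylsilyloxy)-10αH-eremophil-11-ene (not isolated) | C1CC[C@H]2[C@@H]3O[C@]3(O[Si](C)(C)C(C)(C)C)[C@H](C(C)=C)C[C@]2(C)[C@H]1C | intermediate
10 | 9α-(tert-butyldimethylsilyloxy)-10αH-eremophil-11-en-8-one | C1CC[C@H]2[C@H](O[Si](C)(C)C(C)(C)C)C(=O)[C@H](C(C)=C)C[C@]2(C)[C@H]1C | intermediate
11 | 9α-(tert-butyldimethylsilyloxy)-10αH-eremophil-7(11)-en-8-one | C1CC[C@H]2[C@H](O[Si](C)(C)C(C)(C)C)C(=O)C(=C(C)C)C[C@]2(C)[C@H]1C | intermediate
12 | 3α-hydroxy-9α-(tert-butyldimethylsilyloxy)-10αH-eremophil-7(11)-en-8-one | O[C@@H]1CC[C@H]2[C@H](O[Si](C)(C)C(C)(C)C)C(=O)C(=C(C)C)C[C@]2(C)[C@H]1C | intermediate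
13 | (E)-non-3-en-2-one | CCCCC/C=C/C(C)=O | starting material
14 | triethyl (E)-4-phosphonocrotonate | CCOC(=O)/C=C/CP(=O)(OCC)OCC | starting material
15 | lithiated triethyl 4-phosphonocrotonate (not isolated) | CCOC(=O)/C=C/[CH-]P(=O)(OCC)OCC.[Li+] | intermediate
16 | ethyl (2E,4E,6E)-5-methyldodeca-2,4,6-trienoate | CCCCC/C=C/C(C)=C/C=C/C(=O)OCC | intermediate
17 | lithium (2E,4E,6E)-5-methyldodeca-2,4,6-trienoate (not isolated) | CCCCC/C=C/C(C)=C/C=C/C(=O)[O-].[Li+] | intermediate
18 | (2E,4E,6E)-5-methyldodeca-2,4,6-trienoic acid | CCCCC/C=C/C(C)=C/C=C/C(=O)O | intermediate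
19 | 9α-(tert-butyldimethylsilyloxy)-8-oxo-10αH-eremophil-7(11)-en-3α-yl (2E,4E,6E)-5-methyldodeca-2,4,6-trienoate | CCCCC/C=C/C(C)=C/C=C/C(=O)O[C@@H]1CC[C@H]2[C@H](O[Si](C)(C)C(C)(C)C)C(=O)C(=C(C)C)C[C@]2(C)[C@H]1C | intermediate
20 | (1R,2R,4aR,5S,8aR)-5-hydroxy-1,8a-dimethyl-6-oxo-7-(propan-2-ylidene)decahydronaphthalen-2-yl (2E,4E,6E)-5-methyldodeca-2,4,6-trienoate | CCCCC/C=C/C(C)=C/C=C/C(=O)O[C@@H]1CC[C@H]2[C@H](O)C(=O)C(=C(C)C)C[C@]2(C)[C@H]1C | target

Total step count: 12. Longest linear sequence: 10 (steps 1–8, 11 and 12, from 1 to 20). The acid 18 takes 2 steps.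

Steps most likely to fail

1. Step 8 (new method).
The silylated ketone may not bind productively. Hydrogen abstraction may also spread over C2, C3 and the allylic methyl groups, or the 7(11)-alkene may be epoxidised.
The fallback uses known chemistry, sets out from 11 and returns at 19. Non-directed methylene oxidation of 11 with [Fe(PDP)(MeCN)2](SbF6)2, H2O2 and AcOH in MeCN is known to oxidise ring A methylenes of trans-decalin terpenoids that carry their electron-withdrawing groups in the far ring. It also tolerates electron-poor tetrasubstituted alkenes. After separation from the C2 ketone it should give 9α-(tert-butyldimethylsilyloxy)-10αH-eremophil-7(11)-ene-3,8-dione F1.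
Potassium tri-sec-butylborohydride in THF at −78 °C reduces the unhindered saturated C3 ketone in preference to the hindered tetrasubstituted enone. Because C14 blocks the axial β trajectory, it attacks from the equatorial α side and gives the axial alcohol 3β-hydroxy-9α-(tert-butyldimethylsilyloxy)-10αH-eremophil-7(11)-en-8-one F2.
Mitsunobu esterification of F2 with acid 18 (PPh3, diisopropyl azodicarboxylate, toluene, 0 °C) inverts C3 and delivers 19 directly.

2. Step 5.
Proton exchange while ammonia is removed, together with slow silylation, may let the enolate migrate from C9 to the more acidic C7, so that the regiochemical information of the reduction is lost.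
The fallback sets out from 6 and returns at 8. Regiocontrol is taken from kinetic deprotonation instead of reductive enolate generation. The same Li/NH3 reduction is quenched with NH4Cl to isolate the saturated ketone 10αH-eremophil-11-en-8-one F3. This is deprotonated with LiN(i-Pr)2 in THF at −78 °C at the less hindered C9 methylene (C7–H is tertiary and flanked by the isopropenyl group). The enolate is trapped at once with TBSOTf to give 8.

3. Step 4.
Hydrogen abstraction may be shared between C8, C1 and C7, the isopropenyl group may be attacked, and the volatile hydrocarbon may be lost in a large excess of chromium reagent.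
The fallback sets out from 5 and returns at 6. The oxygen is brought in by an ene reaction and then transposed. Schenck ene reaction of the more electron-rich trisubstituted alkene with singlet oxygen (O2, tetraphenylporphyrin, light, CH2Cl2, 0 °C) proceeds from the α face with abstraction of the pseudoaxial 8α-H. This is the course known for 5-ene steroids and for valencene, and it should give 10α-hydroperoxyeremophila-8,11-diene F4.
Reduction with PPh3 gives 10α-hydroxyeremophila-8,11-diene F5. Babler–Dauben oxidative transposition of this tertiary allylic alcohol with pyridinium chlorochromate, [C5H5NH][CrO3Cl], in CH2Cl2 moves the oxygen from C10 to C8 and gives enone 6.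

Further compounds
F1 | step 8 | 9α-(tert-butyldimethylsilyloxy)-10αH-eremophil-7(11)-ene-3,8-dione | O=C1CC[C@H]2[C@H](O[Si](C)(C)C(C)(C)C)C(=O)C(=C(C)C)C[C@]2(C)[C@H]1C
F2 | step 8 | 3β-hydroxy-9α-(tert-butyldimethylsilyloxy)-10αH-eremophil-7(11)-en-8-one | O[C@H]1CC[C@H]2[C@H](O[Si](C)(C)C(C)(C)C)C(=O)C(=C(C)C)C[C@]2(C)[C@H]1C
F3 | step 5 | 10αH-eremophil-11-en-8-one | C1CC[C@H]2CC(=O)[C@H](C(C)=C)C[C@]2(C)[C@H]1C
F4 | step 4 | 10α-hydroperoxyeremophila-8,11-diene | C1CC[C@@]2(OO)C=C[C@H](C(C)=C)C[C@]2(C)[C@H]1C
F5 | step 4 | 10α-hydroxyeremophila-8,11-diene | C1CC[C@@]2(O)C=C[C@H](C(C)=C)C[C@]2(C)[C@H]1C
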